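Retrosynthetic overview
1. Last disconnection: the two phenolic O–H groups are released from a diacetate. No ring is built at any stage. The benzene ring is bought as o-cresol and receives its para oxygen by aerobic oxidation.
2. Key disconnection: C8–C9 of the side chain (numbered from the benzylic CH2), the C(sp3)–C(sp2) bond between the doubly allylic CH2 and the outer CH of the E-CH=CH unit. This is the head-to-tail junction of isoprene units 2 and 3, closed here with the polarity opposite to biosynthetic prenyl transfer.
3. Enabling feature: the skipped diene C6=C7(CH3)–C8H2–C9H=C10H–C11(CH3)(OH). C8 is the unsubstituted end of the allyl unit C8–C7–C6, which can be ionised to an η3-allylpalladium. C9/C10 sit on a carbinol carbon C11 that bears no hydrogen, so they can be carried as a terminal alkyne that takes up H–Zr syn with the metal on C9 only.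
4. C10 half: geraniol → Sharpless epoxide (sets C11) → epoxy chloride → double elimination to (S)-dehydrolinalool.
5. C17 half: o-cresol + geranyl bromide → para-quinone → hydroquinone diacetate → E-selective SeO2 hydroxylation → allylic chloride.

Key step: step 9

Remark: the carbinol carbon of the target is read as S. It has the spatial arrangement of C3 of (2S,3S)-2,3-epoxygeraniol, whose C3–O bond is never broken in the route.

Step 1
Reactants: 1 o-cresol (2-methylphenol); 2 geranyl bromide [(2E)-1-bromo-3,7-dimethylocta-2,6-diene]
Product: 4 geranylcresol [2-((2E)-3,7-dimethylocta-2,6-dien-1-yl)-6-methylphenol], via sodium 2-methylphenolate 3 (not isolated)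
Conditions: NaH, toluene, 0 °C; then 2, rt → 60 °C
Reagents that add atoms: none
Why: Ortho-selective C-allylation of a phenolate (SN2 at the primary allylic carbon): in non-polar toluene the tight sodium ion pair should hold the bromide next to oxygen, so that carbon attack at the only free ortho position is favoured over O-alkylation and para attack, and the E-alkene of the geranyl unit is not involved.

Step 2
Reactants: 4 geranylcresol
Product: 5 geranyltoluquinone [2-((2E)-3,7-dimethylocta-2,6-dien-1-yl)-6-methyl-1,4-benzoquinone]
Conditions: Co(salen) (10 mol %), O2 (1 atm), DMF, rt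
Reagents that add atoms: dioxygen O=O
Why: Cobalt–salen-catalysed aerobic oxidation of a phenol to a para-benzoquinone: both ortho positions are substituted and the para position is free, so the cobalt-bound superoxide should oxygenate the phenoxyl radical at C4 only, with the donor solvent DMF disfavouring C–C dimerisation.

Step 3
Reactants: 5 geranyltoluquinone
Product: 7 geranyltoluquinol diacetate [2-((2E)-3,7-dimethylocta-2,6-dien-1-yl)-6-methylbenzene-1,4-diyl diacetate], via zinc hydroquinone diolate 6 (not isolated)
Conditions: Zn dust, Ac2O, pyridine, 0 °C → rt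
Reagents that add atoms: acetic anhydride CC(=O)OC(C)=O
Why: Reductive acetylation: zinc transfers two electrons to the quinone and the diolate is acylated at once, which stores the air-sensitive hydroquinone as a diester that should tolerate the oxidation, chlorination and coupling steps and is removed under mild base.

Step 4
Reactants: 7 geranyltoluquinol diacetate
Product: 8 allylic alcohol [2-((2E,6E)-8-hydroxy-3,7-dimethylocta-2,6-dien-1-yl)-6-methylbenzene-1,4-diyl diacetate]
Conditions: SeO2 (10 mol %), t-BuOOH (decane solution), salicylic acid (10 mol %), CH2Cl2, 0 °C → rt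
Reagents that add atoms: tert-butyl hydroperoxide CC(C)(C)OO (terminal oxygen source; SeO2, O=[Se]=O, is the catalytic carrier)
Why: Riley allylic oxidation (ene reaction with SeO2 followed by a [2,3]-sigmatropic shift, SeO2 being re-oxidised by t-BuOOH): the sequence is inherently E-selective for the methyl group trans to the chain, and the unhindered isopropylidene terminus should react ahead of the internal C2=C3 alkene.

Step 5
Reactants: 8 allylic alcohol
Product: 9 allylic chloride [2-((2E,6E)-8-chloro-3,7-dimethylocta-2,6-dien-1-yl)-6-methylbenzene-1,4-diyl diacetate]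
Conditions: PPh3, CCl4, MeCN, 0 °C → rt
Reagents that add atoms: carbon tetrachloride ClC(Cl)(Cl)Cl
Why: Appel reaction: chloride displaces the alkoxyphosphonium group by SN2 at the primary allylic carbon under neutral conditions, so neither allylic transposition nor E/Z isomerisation nor loss of the acetates is expected.

Step 6
Reactants: 10 geraniol [(2E)-3,7-dimethylocta-2,6-dien-1-ol]
Product: 11 (2S,3S)-2,3-epoxygeraniol [((2S,3S)-3-methyl-3-(4-methylpent-3-en-1-yl)oxiran-2-yl)methanol]
Conditions: Ti(OiPr)4 (5 mol %), L-(+)-diethyl tartrate (7 mol %), t-BuOOH, 4 Å MS, CH2Cl2, −20 °C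
Reagents that add atoms: tert-butyl hydroperoxide CC(C)(C)OO
Why: Sharpless asymmetric epoxidation: the titanium–tartrate complex binds the allylic alcohol, which directs oxygen to C2=C3 only, and L-(+)-tartrate selects the alkene face that makes both new stereocentres S, C3 being the future carbinol carbon.

Step 7
Reactants: 11 (2S,3S)-2,3-epoxygeraniol
Product: 12 epoxy chloride [(2S,3R)-3-(chloromethyl)-2-methyl-2-(4-methylpent-3-en-1-yl)oxirane]
Conditions: PPh3, CCl4, reflux
Reagents that add atoms: carbon tetrachloride ClC(Cl)(Cl)Cl
Why: Appel reaction at the primary carbinol carbon, which leaves both oxirane C–O bonds and thus both stereocentres untouched (the descriptor at the CH carbon changes to R only through the priority of chlorine).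

Step 8
Reactants: 12 epoxy chloride
Product: 14 (S)-dehydrolinalool [(3S)-3,7-dimethyloct-6-en-1-yn-3-ol], via dilithium alkoxide acetylide 13 (not isolated)
Conditions: n-BuLi (3.1 equiv), THF, −78 °C → −20 °C; then H2O
Reagents that add atoms: none
Why: Base-induced double elimination of a 2,3-epoxy chloride to a propargylic alcohol: deprotonation of CH2Cl opens the oxirane by breaking the C2–O bond, loss of HCl then gives the alkyne, the third equivalent of base rests on the acetylide, and the C3–O bond is never broken so that the S configuration is retained.

Step 9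
Reactants: 14 (S)-dehydrolinalool; 9 allylic chloride
Product: 16 target diacetate [2-((2E,6E,9E,11S)-11-hydroxy-3,7,11,15-tetramethylhexadeca-2,6,9,14-tetraen-1-yl)-6-methylbenzene-1,4-diyl diacetate], via O-zirconated alkenylzirconocene chloride 15 (not isolated)
Conditions: 14 (1.2 equiv), Cp2Zr(H)Cl (2.5 equiv), THF, 0 °C → rt, dark; then 9 (1.0 equiv), ZnCl2 (1.2 equiv), Pd(PPh3)4 (5 mol %), THF, 0 °C → rt; aq NaHCO3
Reagents that add atoms: none
Why: Cp2Zr(H)Cl first turns the tertiary O–H into a zirconium alkoxide (protection in the flask) and then adds H–Zr syn across the terminal alkyne with zirconium on the outer carbon, because the inner carbon is shielded by the fully substituted carbinol carbon, so the E geometry of C9=C10 is fixed by the mechanism and the trisubstituted C14=C15 alkene is left alone. Zerovalent palladium ionises the primary allylic chloride 9 to a syn-η3-allylpalladium chloride spanning C8–C7–C6, ZnCl2 shuttles the alkenyl group from zirconium to palladium and is regenerated, and inner-sphere reductive elimination forms C8–C9. The closest known reaction type is the one-flask hydrozirconation/Negishi alkenyl–allyl coupling used for stereodefined 1,4-dienes. No ring is closed and no new stereocentre is made: C11 comes in with 14 and is not touched, since its C–O bond stays intact as the alkoxide. The step needs linear over branched regioselectivity and retention of both alkene geometries: the allyl unit offers an unsubstituted CH2 terminus against a secondary CH terminus beside the C7 methyl group, and fast transmetalation from zinc should let reductive elimination outrun syn–anti isomerisation of the allyl unit and migration of the skipped diene into conjugation. In one operation the step should thus deliver the complete C27 skeleton, the E-disubstituted alkene and the skipped diene from two halves that each derive from a C10 geranyl unit.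

Step 10
Reactants: 16 target diacetate
Product: 17 target [2-((2E,6E,9E,11S)-11-hydroxy-3,7,11,15-tetramethylhexadeca-2,6,9,14-tetraen-1-yl)-6-methylbenzene-1,4-diol]
Conditions: K2CO3 (20 mol %), degassed MeOH, argon, 0 °C → rt; aq NH4Cl
Reagents that add atoms: none
Why: Base-catalysed transesterification of the two aryl acetates with methanol, which should be far faster than any reaction of the tertiary allylic alcohol or the skipped diene, while exclusion of air keeps the hydroquinone from oxidising to the quinone and no stereocentre is affected.

Compound list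
1 | o-cresol (2-methylphenol) | Cc1ccccc1O | starting material
2 | geranyl bromide, (2E)-1-bromo-3,7-dimethylocta-2,6-diene | CC(C)=CCC/C(C)=C/CBr | starting material
3 | sodium 2-methylphenolate (not isolated) | Cc1ccccc1[O-].[Na+] | intermediate
4 | geranylcresol, 2-((2E)-3,7-dimethylocta-2,6-dien-1-yl)-6-methylphenol | CC(C)=CCC/C(C)=C/Cc1cccc(C)c1O | intermediate
5 | geranyltoluquinone, 2-((2E)-3,7-dimethylocta-2,6-dien-1-yl)-6-methyl-1,4-benzoquinone | CC(C)=CCC/C(C)=C/CC1=CC(=O)C=C(C)C1=O | intermediate
6 | zinc 2-geranyl-6-methylbenzene-1,4-diolate (not isolated) | CC(C)=CCC/C(C)=C/Cc1cc([O-])cc(C)c1[O-].[Zn+2] | intermediate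
7 | geranyltoluquinol diacetate, 2-((2E)-3,7-dimethylocta-2,6-dien-1-yl)-6-methylbenzene-1,4-diyl diacetate | CC(C)=CCC/C(C)=C/Cc1cc(OC(C)=O)cc(C)c1OC(C)=O | intermediate
8 | allylic alcohol, 2-((2E,6E)-8-hydroxy-3,7-dimethylocta-2,6-dien-1-yl)-6-methylbenzene-1,4-diyl diacetate | OC/C(C)=C/CC/C(C)=C/Cc1cc(OC(C)=O)cc(C)c1OC(C)=O | intermediate
9 | allylic chloride, 2-((2E,6E)-8-chloro-3,7-dimethylocta-2,6-dien-1-yl)-6-methylbenzene-1,4-diyl diacetate | ClC/C(C)=C/CC/C(C)=C/Cc1cc(OC(C)=O)cc(C)c1OC(C)=O | intermediate
10 | geraniol, (2E)-3,7-dimethylocta-2,6-dien-1-ol | CC(C)=CCC/C(C)=C/CO | starting material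
11 | (2S,3S)-2,3-epoxygeraniol (CH2OH and CH3 cis on the oxirane) | CC(C)=CCC[C@]1(C)O[C@H]1CO | intermediate
12 | epoxy chloride, (2S,3R)-3-(chloromethyl)-2-methyl-2-(4-methylpent-3-en-1-yl)oxirane | CC(C)=CCC[C@]1(C)O[C@H]1CCl | intermediate
13 | dilithium alkoxide acetylide of 14 (not isolated) | CC(C)=CCC[C@](C)([O-])C#[C-].[Li+].[Li+] | intermediate
14 | (S)-dehydrolinalool, (3S)-3,7-dimethyloct-6-en-1-yn-3-ol | CC(C)=CCC[C@](C)(O)C#C | intermediate
15 | O-zirconated (1E,3S)-alkenylzirconocene chloride from 14, Cp2ZrCl on O3 and on C1 (not isolated) | CC(C)=CCC[C@](C)(O[Zr](Cl)(C1C=CC=C1)C1C=CC=C1)/C=C/[Zr](Cl)(C1C=CC=C1)C1C=CC=C1 | intermediate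
16 | target diacetate, 2-((2E,6E,9E,11S)-11-hydroxy-3,7,11,15-tetramethylhexadeca-2,6,9,14-tetraen-1-yl)-6-methylbenzene-1,4-diyl diacetate | CC(C)=CCC[C@](C)(O)/C=C/C/C(C)=C/CC/C(C)=C/Cc1cc(OC(C)=O)cc(C)c1OC(C)=O | intermediate
17 | CNP0297794.1, 2-((2E,6E,9E,11S)-11-hydroxy-3,7,11,15-tetramethylhexadeca-2,6,9,14-tetraen-1-yl)-6-methylbenzene-1,4-diol | CC(C)=CCC[C@](C)(O)/C=C/C/C(C)=C/CC/C(C)=C/Cc1cc(O)cc(C)c1O | target

Total step count: 10
Longest linear sequence: 7 steps (steps 1, 2, 3, 4, 5, 9, 10)

Steps most likely to fail

Step 9.
- What may go wrong: bond formation at the substituted allyl terminus. Syn–anti isomerisation of the allylpalladium could also erode the E geometry at C6=C7. Hydride could be transferred from left-over Zr–H to the allylic chloride or the acetates.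
- Fallback: it sets out from 14 and 9 and forms the same C8–C9 bond at the alkyne oxidation level. Copper-mediated alkynyl–allyl coupling of the free alkynol with the chloride (CuI, NaI, K2CO3, DMF, rt) should give the skipped enyne diacetate F1.
- Hydroxyl-directed trans-hydroalumination follows, with NaAlH2(OCH2CH2OMe)2 (THF, 0 °C → rt, then aqueous potassium sodium tartrate under argon). It should reduce only the propargylic alkyne to the E-alkene and cleave both aryl acetates in the same operation.
- This path comes back to the route at 17.

Step 1.
- What may go wrong: O-alkylation, para or ipso C-alkylation, and double alkylation of the phenolate.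
- Fallback: it sets out from 1 and replaces ambident phenolate chemistry by a regiodefined aryl metal. MOMCl and i-Pr2NEt in CH2Cl2 should give the cresol MOM ether F2.
- Directed ortho-lithiation (n-BuLi, TMEDA, Et2O, 0 °C) at the only free position beside the OMOM group should give the ortho-lithiated MOM ether F3.
- Transmetalation with CuBr·SMe2 and SN2 allylation with geranyl bromide 2 should give the geranylated MOM ether F4.
- Mild acetal exchange (pyridinium tosylate, MeOH, 40 °C) comes back to the route at 4.

Step 4.
- What may go wrong: competing oxidation at the allylic positions of the internal alkene or at the benzylic CH2, and over-oxidation of the new alcohol.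
- Fallback: it sets out from 7 and exchanges the alkene terminus instead of oxidising a C–H bond. Cross metathesis with methacrolein (second-generation Hoveyda–Grubbs catalyst, CH2Cl2, 40 °C) should engage only the sterically accessible isopropylidene end and give the E-configured terminal enal F5.
- Luche reduction (NaBH4, CeCl3·7H2O, MeOH, −40 °C) comes back to the route at 8.

Further compounds
F1 | step 9 | skipped enyne diacetate, 2-((2E,6E,11S)-11-hydroxy-3,7,11,15-tetramethylhexadeca-2,6,14-trien-9-yn-1-yl)-6-methylbenzene-1,4-diyl diacetate | CC(C)=CCC[C@](C)(O)C#CC/C(C)=C/CC/C(C)=C/Cc1cc(OC(C)=O)cc(C)c1OC(C)=O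
F2 | step 1 | cresol MOM ether, 1-(methoxymethoxy)-2-methylbenzene | COCOc1ccccc1C
F3 | step 1 | ortho-lithiated MOM ether, [2-(methoxymethoxy)-3-methylphenyl]lithium | [Li]c1cccc(C)c1OCOC
F4 | step 1 | geranylated MOM ether, 1-((2E)-3,7-dimethylocta-2,6-dien-1-yl)-2-(methoxymethoxy)-3-methylbenzene | CC(C)=CCC/C(C)=C/Cc1cccc(C)c1OCOC
F5 | step 4 | terminal enal, 2-((2E,6E)-3,7-dimethyl-8-oxoocta-2,6-dien-1-yl)-6-methylbenzene-1,4-diyl diacetate | O=C/C(C)=C/CC/C(C)=C/Cc1cc(OC(C)=O)cc(C)c1OC(C)=O
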